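Readings and results were computed on assumed constants; the scatter is artificial.

The unit of my books was the point, a hundredth of the substrate charged, and each point had to end as substrate, intermediate or product.

common to all: substrate 1.7 M; free catalyst 17 mM; second catalyst 6.6 mM
- larch: reagent 1.3 M; run made earlier
- ash: reagent 2.8 M; run made earlier
- flask: reagent 1.87 M; time 3.0 h

| run | time / min | substrate / % | product / % |
|---|---|---|---|
| larch | 8.00 | 97 | 0 |
| larch | 15.0 | 96 | 0 |
| larch | 25.0 | 91 | 6 |
| larch | 40.0 | 85 | 9 |
| larch | 60.0 | 80 | 7 |
| larch | 120 | 67 | 24 |
| ash | 8.00 | 98 | 3 |
| ash | 15.0 | 92 | 1 |
| ash | 25.0 | 91 | 4 |
| ash | 40.0 | 87 | 11 |
| ash | 60.0 | 78 | 11 |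
| ash | 120 | 62 | 32 |

(each reading ± 2 percentage points)

- the reaction counts as stopped when no species that holds the substrate changes by six tenths of a point or more over the second half of the time

- why nothing more happens at 3.0 h, or that something still does (no working catalyst is left / forward and back rates have come level / the reagent has run out first / it is still moving / all of the substrate has reacted)
- part of the substrate gone at 3.0 h
- the product standing at 3.0 h, as a percentage of the substrate charged
- the intermediate standing at 3.0 h, as a percentage of the substrate charged

I took one reagent per product, so in the flask substrate, charged at 1.7 M against 1.87 M of reagent, was the limiting reagent, and I kept the flask's books in it.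

The first entry was substrate left. Ash had more than twice the reagent of larch, yet their last readings were 67 % and 62 %, 5 percentage points apart with a scatter of 2 points on each. So I ignored reagent and averaged the two first-order constants, which gave 0.220 /h. Assuming free catalyst carries this step, I divided by its charge and got 12.9 /M/h: the substrate constant per free catalyst.

For the flask this left 51.7 % at 3.0 h, so 48.3 % was gone. Holding substrate at the mean of its start and end gave 50.0 % instead, an error of 1.7 points.

The second entry was intermediate. The points missing from the last readings, at 120 min, averaged 7.50 %, and I assumed that reading would hold unchanged at 3.0 h in the flask, whose reagent lay between those of larch and ash.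

The third entry closed the books: I reckoned product in the flask at 40.8 %, which at one reagent per product meant 0.694 M of the reagent. By this reckoning substrate still fell 20 points over the second half, so I booked the flask as moving.

The forecast held that it is still moving, with 49 % gone, 43 % product and 6 % intermediate, and it noted: "Neither run shows a plateau".

The flask's answer was that it is still moving, with 48.5 % gone, 41.3 % product and 7.21 % intermediate. At 3.00 h, intermediate in the flask was being made at 0.975 of the rate at which it was used up, each step taken net.

    substrate + free catalyst → free catalyst + intermediate (k = 13.0 /M/h)
    reagent + second catalyst + intermediate → second catalyst + product (k = 210 /M²/h)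

The substrate constant per free catalyst on this flask's charge left 51.7 % of substrate, and the flask held 51.5 %. The neighbour flask with 0.043 M of free catalyst then got 18.9 % from the same constant, and that neighbour held 18.7 %.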